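**Plan**

Locants: C1 = C(OH)(CH2OBz), C2 = C=O, C3=C4, C5 = CHOBz, C6 = CHOH, C7 = CH2 on C1. Retrosynthesis: both benzoates and a C1/C6 acetonide are removed, the C2 carbonyl is tied back to the C5 oxygen as a methoxy ketal bridge, and the carbocycle is cut at C1–C2 and C5–C6.
Enabling feature: the ring is a 4-oxycyclohex-2-enone (oxygen on C2 and C5 across the C3=C4 alkene, i.e. a masked 2-alkoxyfuran whose ring oxygen ends on C5) joined to a cis C1/C6 diol with C7 on C1 (a cis-dioxygenated acrylate, held as a 1,3-dioxol-2-one ring).
Forward: glycerol carbonate is converted into the dioxolone acyl oxazolidinone (3 steps); one cycloaddition with 2-methoxyfuran forms the only carbocycle as a 7-oxanorbornene ketal; reduction, C7 benzoylation, acid opening of the oxa-bridge (enone and C5–OH), acetonide formation, C5 benzoylation and acid deprotection complete the route.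
Stereochemistry: the chiral copper catalyst selects the dienophile face (C1 and C6, cis through the dioxolone ring), the endo position of the carbonate places the C5 oxygen trans to the C6 oxygen, and no later step breaks a bond at C1, C5 or C6.

Key step: step 4

Assumption: dienophile 7 is taken to bind Cu(II) through both imide carbonyl groups in the planar s-cis arrangement known for acryloyl oxazolidinones; on that model the (R,R)-ligand exposes the required face, and the equally available (S,S)-ligand would be used if the sense proves opposite.
Note on names: from compound 9 onwards the target locants C1–C7 are used and the oxygen bridge is written as 2,5-epoxy.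

Step 1
Reactants: 1 glycerol carbonate (racemic 4-(hydroxymethyl)-1,3-dioxolan-2-one)
Product: 2 2-oxo-1,3-dioxolane-4-carboxylic acid (racemic)
Conditions: TEMPO (10 mol %), PhI(OAc)2 (2.2 equiv), MeCN/H2O 1:1, rt
Reagents that add atoms: water, O
Why: Oxoammonium (TEMPO) oxidation of a primary alcohol through the aldehyde hydrate to the acid runs in weakly acidic aqueous acetonitrile, where the five-membered carbonate should survive; the stereocentre of 1 need not be defined because step 3 removes it.

Step 2
Reactants: 2 2-oxo-1,3-dioxolane-4-carboxylic acid, 3 2-oxazolidinone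
Product: 5 3-(2-oxo-1,3-dioxolane-4-carbonyl)oxazolidin-2-one, via acid chloride 4 (not isolated)
Conditions: (COCl)2, DMF (cat.), CH2Cl2, 0 °C to rt, evaporate; then 3, n-BuLi, THF, −78 °C, add crude 4
Reagents that add atoms: oxalyl chloride, O=C(Cl)C(=O)Cl (chlorine of intermediate 4 only); 2-oxazolidinone (3), O=C1NCCO1
Why: DMF-catalysed (Vilsmeier-type) acid chloride formation followed by N-acylation of the lithium salt of 3 is the standard route to N-acyl oxazolidinones, and at −78 °C acylation should outrun deprotonation next to the carbonyl group and attack on the carbonate.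

Step 3
Reactants: 5 3-(2-oxo-1,3-dioxolane-4-carbonyl)oxazolidin-2-one
Product: 7 3-(2-oxo-1,3-dioxole-4-carbonyl)oxazolidin-2-one, via 4-bromodioxolanone imide 6 (not isolated)
Conditions: NBS (1.05 equiv), AIBN (cat.), PhCF3, 80 °C; filter cold; Et3N (1.1 equiv), 0 °C
Reagents that add atoms: N-bromosuccinimide, O=C1CCC(=O)N1Br (bromine of intermediate 6 only)
Why: Wohl–Ziegler-type radical bromination should select the captodative C–H between the imide carbonyl and the carbonate oxygen, as in 1,3-dioxolan-4-ones, and amine-induced dehydrobromination then gives the ring alkene in the manner of the chloroethylene carbonate to vinylene carbonate conversion; bromination at the neighbouring CH2 would lead to the same alkene.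

Step 4
Reactants: 7 3-(2-oxo-1,3-dioxole-4-carbonyl)oxazolidin-2-one, 8 2-methoxyfuran
Product: 9 3-{[(1S,2S,5R,6S)-1,6-(carbonyldioxy)-2-methoxy-2,5-epoxycyclohex-3-en-1-yl]carbonyl}oxazolidin-2-one (endo carbonate, exo imide)
Conditions: [Cu((R,R)-t-Bu-box)](SbF6)2 (10 mol %), 8 (1.5 equiv), CH2Cl2, −78 °C; Et3N quench at −78 °C, cold filtration through Et3N-deactivated silica, used at once
Reagents that add atoms: none
Why: Proposed new method: chelation of both imide carbonyl groups of 7 to square-planar Cu(II) lowers the LUMO, so that furan C5 (largest HOMO coefficient) bonds to the β-carbon C6 ahead of the methoxy-bearing furan C2 bonding to C1, either as a concerted asynchronous [4+2] or as a Mukaiyama–Michael addition whose 2-methoxyfuranium ion is captured at C1 by the copper enolate; the closest known reaction types are the Cu(II)–bis(oxazoline)-catalysed Diels–Alder reaction of furan with acryloyl oxazolidinones and the thermal cycloaddition of furans to vinylene carbonate. The six-membered carbocycle C1–C6 closes by [4+2] cycloaddition (in the stepwise limit a 6-(enolexo)-exo-trig attack of the enolate on the oxocarbenium ion), leaving the furan oxygen as the C2–O–C5 bridge of a 7-oxanorbornene. C1 and C6 are set by the ligand: the tert-butyl group of the (R,R)-ligand should cover the Re face of the bound alkene, the furan adds to the Si face, and suprafacial addition to the dioxolone ring keeps the two C–O bonds cis. C5 and the ketal carbon C2 follow from the endo position of the carbonate ring (imide exo), which is expected because the α-oxygen substituent should act like the α-substituent of methacrolein or 2-acyloxyacroleins, which place the carbonyl group exo, and because the bulky copper-bound imide avoids the concave face. The step thus needs regio-, endo- and facial selectivity, secured in turn by the pairing of furan C5 with the imide β-carbon, by the α-oxy substituent together with catalyst bulk, and by the C2-symmetric ligand; C1 carries no hydrogen, so the adduct cannot aromatise, and the low temperature and basic quench are meant to suppress proton loss from the furanium ion and opening of the ketal.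

Step 5
Reactants: 9 cycloadduct
Product: 10 (1S,2S,5R,6S)-1-(hydroxymethyl)-2-methoxy-2,5-epoxycyclohex-3-ene-1,6-diol
Conditions: LiAlH4 (3 equiv), THF, −40 to 0 °C; aqueous NaOH work-up
Reagents that add atoms: none
Why: Hydride reduction with LiAlH4 should convert the activated imide carbonyl into the primary alcohol (releasing the oxazolidinone) and then the cyclic carbonate into the diol and methanol, while the ketal, the isolated alkene and all four stereocentres are inert to hydride and the basic work-up spares the bridge.

Step 6
Reactants: 10 triol, 11 benzoyl chloride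
Product: 12 [(1S,2S,5R,6S)-1,6-dihydroxy-2-methoxy-2,5-epoxycyclohex-3-en-1-yl]methyl benzoate
Conditions: BzCl (1.05 equiv), pyridine, CH2Cl2, −20 °C
Reagents that add atoms: benzoyl chloride (11), O=C(Cl)c1ccccc1
Why: Site-selective O-acylation: the primary C7 hydroxyl should react much faster than the tertiary C1 hydroxyl and the secondary C6 hydroxyl on the concave endo face.

Step 7
Reactants: 12 mono-benzoate
Product: 13 [(1S,5R,6S)-1,5,6-trihydroxy-2-oxocyclohex-3-en-1-yl]methyl benzoate
Conditions: PPTS (10 mol %), THF/H2O 4:1, rt
Reagents that add atoms: water, O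
Why: Acid-catalysed ketal hydrolysis: ionisation of the strained bicyclic mixed ketal gives an allyl-stabilised oxocarbenium ion that water converts into the C2 ketone with loss of methanol, the bridge oxygen stays on C5 with its configuration because the C5–O bond is never broken, and the quaternary C1 rules out aromatisation by dehydration.

Step 8
Reactants: 13 triol enone
Product: 14 [(1S,5R,6S)-5-hydroxy-1,6-(isopropylidenedioxy)-2-oxocyclohex-3-en-1-yl]methyl benzoate
Conditions: 2,2-dimethoxypropane, PPTS (cat.), acetone, rt
Reagents that add atoms: 2,2-dimethoxypropane, COC(C)(C)OC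
Why: Isopropylidene acetal formation (transketalisation) should select the cis C1/C6 diol, which gives a cis-fused dioxolane, over the trans C5/C6 pair, so that only the C5 hydroxyl stays free.

Step 9
Reactants: 14 acetonide alcohol, 11 benzoyl chloride
Product: 15 [(1S,5R,6S)-5-(benzoyloxy)-1,6-(isopropylidenedioxy)-2-oxocyclohex-3-en-1-yl]methyl benzoate
Conditions: BzCl (1.5 equiv), pyridine, DMAP (cat.), CH2Cl2, 0 °C
Reagents that add atoms: benzoyl chloride (11), O=C(Cl)c1ccccc1
Why: DMAP-catalysed acylation of the only free (allylic secondary) hydroxyl; the mild amine base and low temperature should avoid elimination at the γ-position of the enone, and C5 keeps its configuration because its C–O bond is untouched.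

Step 10
Reactants: 15 acetonide dibenzoate
Product: 16 zeylenone, [(1S,5R,6S)-5-(benzoyloxy)-1,6-dihydroxy-2-oxocyclohex-3-en-1-yl]methyl benzoate
Conditions: TFA/H2O 9:1, 0 °C to rt
Reagents that add atoms: none
Why: Acid hydrolysis of the isopropylidene acetal should free the cis C1/C6 diol while both benzoates are stable to acid, and the absence of base excludes benzoyl migration and elimination.

**Compound list**

1 | glycerol carbonate, racemic 4-(hydroxymethyl)-1,3-dioxolan-2-one | OCC1COC(=O)O1 | starting material
2 | 2-oxo-1,3-dioxolane-4-carboxylic acid (racemic) | O=C(O)C1COC(=O)O1 | intermediate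
3 | 2-oxazolidinone | O=C1NCCO1 | starting material
4 | 2-oxo-1,3-dioxolane-4-carbonyl chloride (racemic, not isolated) | O=C(Cl)C1COC(=O)O1 | intermediate
5 | 3-(2-oxo-1,3-dioxolane-4-carbonyl)oxazolidin-2-one (racemic) | O=C(N1CCOC1=O)C1COC(=O)O1 | intermediate
6 | 3-(4-bromo-2-oxo-1,3-dioxolane-4-carbonyl)oxazolidin-2-one (racemic, not isolated) | O=C(N1CCOC1=O)C1(Br)COC(=O)O1 | intermediate
7 | 3-(2-oxo-1,3-dioxole-4-carbonyl)oxazolidin-2-one | O=C(N1CCOC1=O)C1=COC(=O)O1 | intermediate
8 | 2-methoxyfuran | COc1ccco1 | starting material
9 | 3-{[(1S,2S,5R,6S)-1,6-(carbonyldioxy)-2-methoxy-2,5-epoxycyclohex-3-en-1-yl]carbonyl}oxazolidin-2-one (endo carbonate, exo imide 7-oxanorbornene) | O=C(N1CCOC1=O)[C@@]1(OC(=O)O2)[C@]3(OC)C=C[C@@H](O3)[C@@H]12 | intermediate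
10 | (1S,2S,5R,6S)-1-(hydroxymethyl)-2-methoxy-2,5-epoxycyclohex-3-ene-1,6-diol | OC[C@@]1(O)[C@]2(OC)C=C[C@@H](O2)[C@@H]1O | intermediate
11 | benzoyl chloride | O=C(Cl)c1ccccc1 | starting material
12 | [(1S,2S,5R,6S)-1,6-dihydroxy-2-methoxy-2,5-epoxycyclohex-3-en-1-yl]methyl benzoate | O=C(OC[C@@]1(O)[C@]2(OC)C=C[C@@H](O2)[C@@H]1O)c1ccccc1 | intermediate
13 | [(1S,5R,6S)-1,5,6-trihydroxy-2-oxocyclohex-3-en-1-yl]methyl benzoate | O=C(OC[C@@]1(O)C(=O)C=C[C@@H](O)[C@@H]1O)c1ccccc1 | intermediate
14 | [(1S,5R,6S)-5-hydroxy-1,6-(isopropylidenedioxy)-2-oxocyclohex-3-en-1-yl]methyl benzoate | O=C(OC[C@@]1(OC(C)(C)O2)C(=O)C=C[C@@H](O)[C@@H]12)c1ccccc1 | intermediate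
15 | [(1S,5R,6S)-5-(benzoyloxy)-1,6-(isopropylidenedioxy)-2-oxocyclohex-3-en-1-yl]methyl benzoate | O=C(OC[C@@]1(OC(C)(C)O2)C(=O)C=C[C@@H](OC(=O)c3ccccc3)[C@@H]12)c1ccccc1 | intermediate
16 | zeylenone, [(1S,5R,6S)-5-(benzoyloxy)-1,6-dihydroxy-2-oxocyclohex-3-en-1-yl]methyl benzoate | O=C(OC[C@@]1(O)C(=O)C=C[C@@H](OC(=O)c2ccccc2)[C@@H]1O)c1ccccc1 | target

**Step count**

Total: 10 steps. Longest linear sequence: 10 steps (1 to 16); 3, 8 and 11 are bought.

**Steps most likely to fail**

Step 4. The copper-bound intermediate may lose a proton from the furanium ion (Friedel–Crafts-type substitution of the furan) or expel the carbonate oxygen from the enolate instead of closing the ring. The adduct may also revert or ionise on warming. The α-oxygenated imide may bind out of plane, which would erode facial and endo/exo selectivity. The fallback moves stereocontrol to a covalently bound auxiliary and a separation, and uses no Lewis acid. It sets out from acid 2 and returns at triol 10. The chloride 4 is made as in step 2 and used to acylate lithiated (S)-4-tert-butyl-2-oxazolidinone (commercial, no weak C–H bonds), which should give the saturated auxiliary imide F1 as both epimers at the dioxolane carbon; this is of no consequence. Radical bromination with NBS as in step 3 should give the tertiary bromide F2, and triethylamine then the chiral dioxolone imide F3. F3 and 2-methoxyfuran 8 are combined in CH2Cl2 at 25 °C, or at 12 kbar if the reaction is slow. This is a plain thermal or high-pressure furan Diels–Alder reaction in which neither a metal enolate nor a free furanium ion is formed. Because the adducts are diastereomers, the one with the (1S,2S,5R,6S) ring, the auxiliary-bearing cycloadduct F4, can be separated by chromatography or crystallisation whatever the intrinsic face and endo/exo preference. LiAlH4 as in step 5 then removes auxiliary and carbonate and gives 10.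

Step 3. Bromine atoms may abstract hydrogen from the oxazolidinone CH2 groups or brominate twice. The amine may open the carbonate ring by elimination or add to the electrophilic product. The fallback brominates by an ionic path before the oxazolidinone is present. It sets out from acid 2 and returns at bromide 6. The acid is converted into chloride 4 with SOCl2 and α-brominated in the same medium under Hell–Volhard–Zelinsky-type conditions (NBS, catalytic HBr, 70 °C), which should give the α-bromo acid chloride F5. Acylation of lithiated 3 with F5 at −78 °C gives 6, which is dehydrobrominated with Et3N as before.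

Step 5. The carbonate may be opened before the imide is reduced, after which the freed C1 alkoxide can attack the ring carbonyl of the oxazolidinone (acyl transfer and ring opening instead of clean reduction). Hydride may also attack that ring carbonyl directly at the hindered acyl group. The fallback separates the two events and removes the carbonate by transesterification instead of reduction. It sets out from 9 and returns at 10. NaBH4 in THF/H2O at 0 °C should reduce only the imide and give the hydroxymethyl carbonate F6. K2CO3 in MeOH at rt then methanolyses the carbonate to triol 10; any migration of the carbonate onto the primary hydroxyl is harmless, since every isomer gives the same triol.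

**Further compounds**

F1 | step 4 | (4S)-4-tert-butyl-3-(2-oxo-1,3-dioxolane-4-carbonyl)oxazolidin-2-one (both epimers at the dioxolane carbon) | O=C(N1[C@@H](C(C)(C)C)COC1=O)C1COC(=O)O1
F2 | step 4 | (4S)-3-(4-bromo-2-oxo-1,3-dioxolane-4-carbonyl)-4-tert-butyloxazolidin-2-one | O=C(N1[C@@H](C(C)(C)C)COC1=O)C1(Br)COC(=O)O1
F3 | step 4 | (4S)-4-tert-butyl-3-(2-oxo-1,3-dioxole-4-carbonyl)oxazolidin-2-one | O=C(N1[C@@H](C(C)(C)C)COC1=O)C1=COC(=O)O1
F4 | step 4 | (4S)-4-tert-butyl-3-{[(1S,2S,5R,6S)-1,6-(carbonyldioxy)-2-methoxy-2,5-epoxycyclohex-3-en-1-yl]carbonyl}oxazolidin-2-one | O=C(N1[C@@H](C(C)(C)C)COC1=O)[C@@]1(OC(=O)O2)[C@]3(OC)C=C[C@@H](O3)[C@@H]12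
F5 | step 3 | 4-bromo-2-oxo-1,3-dioxolane-4-carbonyl chloride (racemic) | O=C(Cl)C1(Br)COC(=O)O1
F6 | step 5 | (1S,2S,5R,6S)-1-(hydroxymethyl)-2-methoxy-2,5-epoxycyclohex-3-ene-1,6-diyl carbonate | OC[C@@]1(OC(=O)O2)[C@]3(OC)C=C[C@@H](O3)[C@@H]12
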